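The retrosynthesis first removes thirteen O-benzyl groups and the two C3–O gallate esters. It then traces both C3 oxygens back to C4 ketones and finally cuts the two flavan C2–aryl bonds, which leaves one benzotropolone and two chromones.
Enabling feature: C1 (benzo ring) and C7 (seven-membered ring) of the benzo[7]annulen-5-one each carry a stereogenic flavan C2. That carbon is the β-carbon C2 of a 5,7-dioxygenated chromen-4-one, which already contains ring A, O1 and C4.
Forward: the benzo[7]annulenone bicycle is made first by oxidative condensation of 4-bromocatechol with 4-bromopyrogallol, then benzylated and borylated at C1 and C7. Rings A and C arrive preformed in the chromone, and one twofold conjugate arylation joins the three pieces without closing a ring.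
Each C4 ketone is then moved to C3 (reduction, dehydration, epoxidation–rearrangement), reduced and galloylated, and all benzyl groups are removed.
Stereochemistry: both C2 centres come from the chiral pyridine-oxazoline ligand on palladium. Both C3 centres come from hydride delivery to the C3 ketone anti to the C2 substituent (2,3-cis).

Key step: step 8

Assumption 1: the constitution is taken as drawn, with the tropolone-bound flavan on C7 next to the C6 hydroxyl, and all four stereocentres R (2,3-cis in both C rings).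
Assumption 2: the facial sense of t-BuPyOx on chromones is taken to parallel that on 3-methylcyclohexenone, where the S ligand gives R products. That face corresponds to 2R in a flavanone, so the R ligand is assigned to the 2S flavanone.

Step 1
Reactants: 1 1,2,3-trimethoxybenzene
Product: 2 1-bromo-2,3,4-trimethoxybenzene
Conditions: NBS (1.0 equiv), MeCN, 0 °C to rt
Reagents that add atoms: N-bromosuccinimide, O=C1CCC(=O)N1Br
Why: Electrophilic aromatic bromination should go to C4, para to one outer methoxy group and ortho to the other, because the twisted central methoxy group activates C5 only weakly.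

Step 2
Reactants: 2 1-bromo-2,3,4-trimethoxybenzene
Product: 3 4-bromobenzene-1,2,3-triol (4-bromopyrogallol)
Conditions: BBr3 (3.5 equiv), CH2Cl2, −78 °C to rt; then H2O
Reagents that add atoms: none
Why: Lewis-acid aryl methyl ether cleavage with BBr3 should remove all three methyl groups and leave the aryl bromide untouched.

Step 3
Reactants: 3 4-bromobenzene-1,2,3-triol; 4 4-bromobenzene-1,2-diol (4-bromocatechol)
Product: 5 1,7-dibromo-3,4,6-trihydroxy-5H-benzo[7]annulen-5-one
Conditions: KIO3 (1.1 equiv), 4 (2 equiv), H2O/acetone, 0 °C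
Reagents that add atoms: none
Why: In this oxidative benzotropolone (purpurogallin-type) condensation the o-quinone from 4 should be attacked at C5 by the free C6 of 3, and re-oxidation and closure onto C2 of 3 give a bicyclo[3.2.1] triketone whose one-carbon bridge (C1 of 3) leaves as CO2, so the bromine of 4 ends at C1 and that of 3 at C7.

Step 4
Reactants: 5 1,7-dibromo-3,4,6-trihydroxy-5H-benzo[7]annulen-5-one
Product: 6 3,4,6-tris(benzyloxy)-1,7-dibromo-5H-benzo[7]annulen-5-one
Conditions: BnBr (4 equiv), K2CO3 (5 equiv), DMF, 60 °C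
Reagents that add atoms: benzyl bromide, BrCc1ccccc1
Why: Williamson etherification should alkylate the tropolone at O6, the only mode that keeps the benzo ring aromatic, and warming with excess base brings in the chelated 4-OH as well.

Step 5
Reactants: 6 3,4,6-tris(benzyloxy)-1,7-dibromo-5H-benzo[7]annulen-5-one
Product: 7 3,4,6-tris(benzyloxy)-1,7-bis(4,4,5,5-tetramethyl-1,3,2-dioxaborolan-2-yl)-5H-benzo[7]annulen-5-one
Conditions: B2pin2 (3 equiv), PdCl2(dppf) (10 mol %), KOAc (6 equiv), 1,4-dioxane, 85 °C
Reagents that add atoms: bis(pinacolato)diboron, CC1(C)OB(OC1(C)C)B1OC(C)(C)C(C)(C)O1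
Why: In this Miyaura borylation zerovalent palladium should insert into the aryl C1–Br bond and into the β-bromoenone-type C7–Br bond, both known substrate classes, while KOAc is too weak a base to start Suzuki homocoupling or to attack the tropone.

Step 6
Reactants: 7 3,4,6-tris(benzyloxy)-1,7-bis(pinacolboryl)-5H-benzo[7]annulen-5-one
Product: 8 [3,4,6-tris(benzyloxy)-5-oxo-5H-benzo[7]annulene-1,7-diyl]diboronic acid
Conditions: NaIO4 (6 equiv), NH4OAc (6 equiv), acetone/H2O, rt
Reagents that add atoms: water, O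
Why: Periodate glycol cleavage of the released pinacol should drive boronate hydrolysis to completion under buffered conditions and give the free boronic acids, the boron form for which the conjugate arylation is documented.

Step 7
Reactants: 9 5,7-dihydroxy-4H-chromen-4-one
Product: 10 5,7-bis(benzyloxy)-4H-chromen-4-one
Conditions: BnBr (2.5 equiv), K2CO3 (4 equiv), DMF, 70 °C
Reagents that add atoms: benzyl bromide, BrCc1ccccc1
Why: Williamson etherification with carbonate should protect the 7-OH first and, on heating, the chelated 5-OH, without opening the pyranone as hydroxide or amines would.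

Step 8
Reactants: 8 [3,4,6-tris(benzyloxy)-5-oxo-5H-benzo[7]annulene-1,7-diyl]diboronic acid; 10 5,7-bis(benzyloxy)-4H-chromen-4-one
Product: 11 1,7-bis[(2S)-5,7-bis(benzyloxy)-4-oxochroman-2-yl]-3,4,6-tris(benzyloxy)-5H-benzo[7]annulen-5-one (bis-(2S)-flavanone)
Conditions: Pd(OCOCF3)2 (20 mol %), (R)-t-BuPyOx [(R)-4-tert-butyl-2-(pyridin-2-yl)-4,5-dihydrooxazole] (24 mol %), NH4PF6 (60 mol %), H2O (10 equiv), 10 (5 equiv), ClCH2CH2Cl, 60 °C, 8 added slowly
Reagents that add atoms: none
Why: Proposed new method: the cationic divalent palladium complex of the pyridine-oxazoline should transmetallate each C–B(OH)2 bond of 8, bind chromone 10, insert its C2=C3 bond into the carbon–palladium bond and release the flavanone by protonolysis of the palladium enolate with water, boron leaving as boric acid. The closest known reaction type is the enantioselective palladium/t-BuPyOx conjugate addition of arylboronic acids to chromones, shown for benzenoid boronic acids but not for boron on a tropone carbon (C7), for a peri-flanked position such as C1, or for two additions from one nucleophile. No ring is closed, since the step only makes the C1–C2 and C7–C2 bonds to the two chromanone units. Each new C2 centre is set on its own by the ligand, whose tert-butyl group leaves one face of the coordinated chromone open to migratory insertion, so the R ligand should give S at both centres, and a wrong-face event at either site leads to a diastereomer that chromatography removes. The step needs insertion to outrun protodeboronation and needs the chromone, not the tropone, to act as acceptor: each boron has only one flanking substituent (the O6-benzyl group at C7, the peri C9–H at C1), the medium is nearly neutral, 8 meets an excess of the unhindered acceptor, and the tropone offers only a fully substituted C7 and a peri-shielded C9.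

Step 9
Reactants: 11 bis-(2S)-flavanone
Product: 12 1,7-bis[(2S,4S)-5,7-bis(benzyloxy)-4-hydroxychroman-2-yl]-3,4,6-tris(benzyloxy)-5H-benzo[7]annulen-5-one (2,4-cis in both C rings)
Conditions: RuCl(p-cymene)[(S,S)-TsDPEN] (10 mol %), HCO2H/Et3N (1:1), CH2Cl2, 30 °C
Reagents that add atoms: none
Why: Noyori asymmetric transfer hydrogenation is known for flavanones, the S,S catalyst is matched with the 2S substrate and should deliver hydride to give the 4S (2,4-cis) alcohol, and the C5 tropone carbonyl, flanked by two fully substituted sp2 carbons and two benzyloxy groups, should not fit the Ru–H/N–H transition state that needs one small flank such as C3H2.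

Step 10
Reactants: 12 bis-(2S,4S)-flavan-4-ol
Product: 14 1,7-bis[(2S)-5,7-bis(benzyloxy)-2H-chromen-2-yl]-3,4,6-tris(benzyloxy)-5H-benzo[7]annulen-5-one (bis-flav-3-ene), via bis-mesylate 13 (not isolated)
Conditions: MsCl (3 equiv), Et3N (8 equiv), CH2Cl2, −20 °C to rt, dark
Reagents that add atoms: none
Why: In this mesylation–elimination the 5,7-dialkoxy ring should make the C4–O bond ionise at once and Et3N removes H3, so the alkene forms under buffered conditions that avoid acid-induced dimerisation and leave C2 untouched.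

Step 11
Reactants: 14 bis-flav-3-ene
Product: 16 1,7-bis[(2R)-5,7-bis(benzyloxy)-3-oxochroman-2-yl]-3,4,6-tris(benzyloxy)-5H-benzo[7]annulen-5-one (bis-flavan-3-one), via bis-epoxide 15 (not isolated)
Conditions: DMDO (2.2 equiv), acetone/CH2Cl2, −40 °C; evaporate cold; InCl3 (10 mol %), CH2Cl2, −20 °C
Reagents that add atoms: dimethyldioxirane, CC1(C)OO1
Why: Dimethyldioxirane epoxidation of flav-3-enes (oxygen anti to the C2 substituent) followed by Meinwald rearrangement should open the benzylic C4–O bond and shift hydride from C3 to C4 to give the C3 ketone, with the electron-rich styrene-type C3=C4 bond reacting well before the tropone double bonds and without borane or hydride reagents near the tropone.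

Step 12
Reactants: 16 bis-(2R)-flavan-3-one
Product: 17 1,7-bis[(2R,3R)-5,7-bis(benzyloxy)-3-hydroxychroman-2-yl]-3,4,6-tris(benzyloxy)-5H-benzo[7]annulen-5-one (2,3-cis in both C rings)
Conditions: LiBH(sec-Bu)3 (2.4 equiv), THF, −78 °C; AcOH quench at −78 °C
Reagents that add atoms: none
Why: Diastereoselective ketone reduction with a bulky borohydride, as used to enter the epi series from benzylated flavan-3-ones, should deliver hydride anti to the C2 substituent and set 3R (cis), and at −78 °C the unconjugated α-oxygenated C3 ketones should be consumed before the hindered tropone reacts or C2 enolises.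

Step 13
Reactants: 17 bis-(2R,3R)-flavan-3-ol; 18 3,4,5-tris(benzyloxy)benzoic acid
Product: 19 bis[3,4,5-tris(benzyloxy)benzoate] of 17 (per-O-benzyl target, 2R,3R in both C rings)
Conditions: 18 (3 equiv), DCC (3 equiv), DMAP (0.5 equiv), CH2Cl2, rt
Reagents that add atoms: none
Why: Steglich esterification acylates the axial 3-OH groups on oxygen, so C3 keeps its configuration, and no other free hydroxyl is present.

Step 14
Reactants: 19 per-O-benzyl digallate
Product: 20 target CNP0283148.1
Conditions: H2 (1 atm), Pd(OH)2/C, THF/MeOH, rt; work-up under argon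
Reagents that add atoms: none
Why: Catalytic hydrogenolysis should cleave all thirteen benzyl ethers under mild conditions that are standard for galloylated flavan-3-ols, and early loss of the O6 benzyl group frees the more aromatic tropolone, which resists ring hydrogenation at ambient pressure.

Compound list
1 | 1,2,3-trimethoxybenzene | COc1cccc(OC)c1OC | starting material
2 | 1-bromo-2,3,4-trimethoxybenzene | COc1ccc(Br)c(OC)c1OC | intermediate
3 | 4-bromobenzene-1,2,3-triol | Oc1ccc(Br)c(O)c1O | intermediate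
4 | 4-bromobenzene-1,2-diol | Oc1ccc(Br)cc1O | starting material
5 | 1,7-dibromo-3,4,6-trihydroxy-5H-benzo[7]annulen-5-one | O=c1c(O)c(Br)ccc2c(Br)cc(O)c(O)c12 | intermediate
6 | 3,4,6-tris(benzyloxy)-1,7-dibromo-5H-benzo[7]annulen-5-one | O=c1c(OCc2ccccc2)c(Br)ccc2c(Br)cc(OCc3ccccc3)c(OCc3ccccc3)c12 | intermediate
7 | 3,4,6-tris(benzyloxy)-1,7-bis(pinacolboryl)-5H-benzo[7]annulen-5-one | CC1(C)OB(c2ccc3c(B4OC(C)(C)C(C)(C)O4)cc(OCc4ccccc4)c(OCc4ccccc4)c3c(=O)c2OCc2ccccc2)OC1(C)C | intermediate
8 | [3,4,6-tris(benzyloxy)-5-oxo-5H-benzo[7]annulene-1,7-diyl]diboronic acid | OB(O)c1ccc2c(B(O)O)cc(OCc3ccccc3)c(OCc3ccccc3)c2c(=O)c1OCc1ccccc1 | intermediate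
9 | 5,7-dihydroxy-4H-chromen-4-one | O=c1ccoc2cc(O)cc(O)c12 | starting material
10 | 5,7-bis(benzyloxy)-4H-chromen-4-one | O=c1ccoc2cc(OCc3ccccc3)cc(OCc3ccccc3)c12 | intermediate
11 | bis-(2S)-flavanone | O=c1c(OCc2ccccc2)c([C@@H]2CC(=O)c3c(OCc4ccccc4)cc(OCc4ccccc4)cc3O2)ccc2c([C@@H]3CC(=O)c4c(OCc5ccccc5)cc(OCc5ccccc5)cc4O3)cc(OCc3ccccc3)c(OCc3ccccc3)c12 | intermediate
12 | bis-(2S,4S)-flavan-4-ol (2,4-cis) | O=c1c(OCc2ccccc2)c([C@@H]2C[C@H](O)c3c(OCc4ccccc4)cc(OCc4ccccc4)cc3O2)ccc2c([C@@H]3C[C@H](O)c4c(OCc5ccccc5)cc(OCc5ccccc5)cc4O3)cc(OCc3ccccc3)c(OCc3ccccc3)c12 | intermediate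
13 | bis-(2S,4S)-4-mesylate of 12 | O=c1c(OCc2ccccc2)c([C@@H]2C[C@H](OS(C)(=O)=O)c3c(OCc4ccccc4)cc(OCc4ccccc4)cc3O2)ccc2c([C@@H]3C[C@H](OS(C)(=O)=O)c4c(OCc5ccccc5)cc(OCc5ccccc5)cc4O3)cc(OCc3ccccc3)c(OCc3ccccc3)c12 | intermediate
14 | bis-(2S)-flav-3-ene | O=c1c(OCc2ccccc2)c([C@@H]2C=Cc3c(OCc4ccccc4)cc(OCc4ccccc4)cc3O2)ccc2c([C@@H]3C=Cc4c(OCc5ccccc5)cc(OCc5ccccc5)cc4O3)cc(OCc3ccccc3)c(OCc3ccccc3)c12 | intermediate
15 | bis(3,4-epoxide) of 14, each oxirane oxygen on the face opposite the C2 substituent | O=c1c(OCc2ccccc2)c([C@@H]2[C@H]3O[C@H]3c4c(OCc5ccccc5)cc(OCc5ccccc5)cc4O2)ccc2c([C@@H]3[C@H]4O[C@H]4c5c(OCc6ccccc6)cc(OCc6ccccc6)cc5O3)cc(OCc3ccccc3)c(OCc3ccccc3)c12 | intermediate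
16 | bis-(2R)-flavan-3-one | O=c1c(OCc2ccccc2)c([C@@H]2C(=O)Cc3c(OCc4ccccc4)cc(OCc4ccccc4)cc3O2)ccc2c([C@@H]3C(=O)Cc4c(OCc5ccccc5)cc(OCc5ccccc5)cc4O3)cc(OCc3ccccc3)c(OCc3ccccc3)c12 | intermediate
17 | bis-(2R,3R)-flavan-3-ol (2,3-cis) | O=c1c(OCc2ccccc2)c([C@@H]2[C@H](O)Cc3c(OCc4ccccc4)cc(OCc4ccccc4)cc3O2)ccc2c([C@@H]3[C@H](O)Cc4c(OCc5ccccc5)cc(OCc5ccccc5)cc4O3)cc(OCc3ccccc3)c(OCc3ccccc3)c12 | intermediate
18 | 3,4,5-tris(benzyloxy)benzoic acid | O=C(O)c1cc(OCc2ccccc2)c(OCc2ccccc2)c(OCc2ccccc2)c1 | starting material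
19 | per-O-benzyl digallate (2R,3R in both C rings) | O=c1c(OCc2ccccc2)c([C@@H]2[C@H](OC(=O)c3cc(OCc4ccccc4)c(OCc4ccccc4)c(OCc4ccccc4)c3)Cc3c(OCc4ccccc4)cc(OCc4ccccc4)cc3O2)ccc2c([C@@H]3[C@H](OC(=O)c4cc(OCc5ccccc5)c(OCc5ccccc5)c(OCc5ccccc5)c4)Cc4c(OCc5ccccc5)cc(OCc5ccccc5)cc4O3)cc(OCc3ccccc3)c(OCc3ccccc3)c12 | intermediate
20 | CNP0283148.1 | O=C(O[C@@H]1Cc2c(O)cc(O)cc2O[C@@H]1c1ccc2c([C@H]3Oc4cc(O)cc(O)c4C[C@H]3OC(=O)c3cc(O)c(O)c(O)c3)cc(O)c(O)c2c(=O)c1O)c1cc(O)c(O)c(O)c1 | target

Total step count: 14. Longest linear sequence: 13 steps (steps 1–6 and 8–14, from 1 to 20).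

Steps most likely to fail

Step 8. Protodeboronation of the C7 and C1 boronic acids may outrun transmetallation and insertion. The troponyl-palladium species may also stall through chelation by the C5 carbonyl, and facial selectivity may erode at the peri-flanked C1 site. The fallback gives up the C2–aryl bond formation and closes O1–C2 instead, using known chemistry; it sets out from 6 and comes back at 11.
- Reductive carbonylation of 6 (Pd(OAc)2, di(1-adamantyl)-n-butylphosphine, CO/H2, TMEDA, toluene, 100 °C) would give 3,4,6-tris(benzyloxy)-5-oxo-5H-benzo[7]annulene-1,7-dicarbaldehyde F1.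
- Separately, commercial methyl 2,4,6-trihydroxybenzoate is dibenzylated (BnBr, K2CO3, acetone) to methyl 2,4-bis(benzyloxy)-6-hydroxybenzoate F2.
- A crossed Claisen condensation of F2 with the enolate made from tert-butyl acetate and LiN(i-Pr)2 gives tert-butyl 3-[2,4-bis(benzyloxy)-6-hydroxyphenyl]-3-oxopropanoate F3.
- Knoevenagel condensation of F1 with two equivalents of F3 (piperidine/AcOH, toluene) gives the bis-alkylidene β-keto ester F4.
- An enantioselective intramolecular oxa-Michael addition, catalysed by the pseudoenantiomer of the cinchona-derived thiourea that serves the 2S series, gives the bis(3-tert-butoxycarbonyl)flavanone F5.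
- TsOH in toluene at 80 °C cleaves the tert-butyl esters and decarboxylates to 11.

Step 9. Hydride may be transferred to the tropone (at C5 or in a conjugate sense), the deactivated 5,7-dialkoxyaryl ketones may not turn over, or the C4 alcohols may ionise and be over-reduced. The fallback protects the tropone as its anion rather than relying on catalyst sterics; it sets out from 11 and comes back at 14.
- Dilute acid (2 M HCl/THF, 50 °C) hydrolyses only the vinylogous-ester-type tropolone ether at O6 to give the 6-hydroxy bis-flavanone F6.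
- NaBH4 in THF/EtOH at 0 °C first deprotonates the tropolone. The resulting tropolonate resists hydride, and the C4 ketones are then reduced to the 6-hydroxy bis-flavan-4-ol F7.
- Catalytic PPTS with 4 Å sieves in toluene at 40 °C dehydrates F7 to the 6-hydroxy bis-flav-3-ene F8.
- BnBr/K2CO3 in DMF at rt restores the O6 benzyl ether to give 14.

Step 3. Oxygen or carbon nucleophiles may displace bromide from the 4-bromo-o-quinone, and the bromopyrogallol may self-condense, so little cross-coupled product may form. The fallback uses a halogen-free quinone partner and introduces the second bromine afterwards; it sets out from 3 and comes back at 5.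
- Co-oxidation of 3 with catechol (KIO3, H2O/acetone, 0 °C) would give 7-bromo-3,4,6-trihydroxy-5H-benzo[7]annulen-5-one F9.
- NBS (1 equiv, MeCN, 0 °C) should then brominate C1, para to the 4-OH and meta to the C5 acyl group. This is the orientation seen with 2-hydroxy-3-alkoxybenzaldehydes, and it gives 5.

Further compounds
F1 | step 8 | 3,4,6-tris(benzyloxy)-5-oxo-5H-benzo[7]annulene-1,7-dicarbaldehyde | O=c1c(OCc2ccccc2)c(C=O)ccc2c(C=O)cc(OCc3ccccc3)c(OCc3ccccc3)c12
F2 | step 8 | methyl 2,4-bis(benzyloxy)-6-hydroxybenzoate | COC(=O)c1c(O)cc(OCc2ccccc2)cc1OCc1ccccc1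
F3 | step 8 | tert-butyl 3-[2,4-bis(benzyloxy)-6-hydroxyphenyl]-3-oxopropanoate | CC(C)(C)OC(=O)CC(=O)c1c(O)cc(OCc2ccccc2)cc1OCc1ccccc1
F4 | step 8 | bis-alkylidene β-keto ester (alkene geometry not fixed) | O=c1c(OCc2ccccc2)c(C=C(C(=O)OC(C)(C)C)C(=O)c2c(O)cc(OCc3ccccc3)cc2OCc2ccccc2)ccc2c(C=C(C(=O)OC(C)(C)C)C(=O)c3c(O)cc(OCc4ccccc4)cc3OCc3ccccc3)cc(OCc3ccccc3)c(OCc3ccccc3)c12
F5 | step 8 | bis(3-tert-butoxycarbonyl)flavanone (C2 as in 11, C3 labile) | O=c1c(OCc2ccccc2)c([C@@H]2C(C(=O)OC(C)(C)C)C(=O)c3c(OCc4ccccc4)cc(OCc4ccccc4)cc3O2)ccc2c([C@@H]3C(C(=O)OC(C)(C)C)C(=O)c4c(OCc5ccccc5)cc(OCc5ccccc5)cc4O3)cc(OCc3ccccc3)c(OCc3ccccc3)c12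
F6 | step 9 | 6-hydroxy bis-(2S)-flavanone | O=c1c(O)c([C@@H]2CC(=O)c3c(OCc4ccccc4)cc(OCc4ccccc4)cc3O2)ccc2c([C@@H]3CC(=O)c4c(OCc5ccccc5)cc(OCc5ccccc5)cc4O3)cc(OCc3ccccc3)c(OCc3ccccc3)c12
F7 | step 9 | 6-hydroxy bis-(2S,4S)-flavan-4-ol | O=c1c(O)c([C@@H]2C[C@H](O)c3c(OCc4ccccc4)cc(OCc4ccccc4)cc3O2)ccc2c([C@@H]3C[C@H](O)c4c(OCc5ccccc5)cc(OCc5ccccc5)cc4O3)cc(OCc3ccccc3)c(OCc3ccccc3)c12
F8 | step 9 | 6-hydroxy bis-(2S)-flav-3-ene | O=c1c(O)c([C@@H]2C=Cc3c(OCc4ccccc4)cc(OCc4ccccc4)cc3O2)ccc2c([C@@H]3C=Cc4c(OCc5ccccc5)cc(OCc5ccccc5)cc4O3)cc(OCc3ccccc3)c(OCc3ccccc3)c12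
F9 | step 3 | 7-bromo-3,4,6-trihydroxy-5H-benzo[7]annulen-5-one | O=c1c(O)c(Br)ccc2ccc(O)c(O)c12
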